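**Plan**

- Retrosynthesis: the first cut is the C9–C10 bond of the henicosyl chain (counted from the methyl end), an sp3–sp3 bond between two plain CH2 groups. It gives 1-bromononane and the 9-BBN adduct of methyl 3-(dodec-11-en-1-yl)-1H-pyrrole-2-carboxylate.
- The second cut is at pyrrole C2–C3 and C4–C5 (Barton–Zard). It gives methyl isocyanoacetate and the nitroalkene from tridec-12-enal and nitromethane; the C13 aldehyde comes from 11-bromoundec-1-ene and ethylene oxide.
- Forward: C11 to C13 chain extension, oxidation, Henry addition, acetylation, pyrrole ring closure through two C–C bonds, and last the chain is joined by one-pot hydroboration and alkyl–alkyl Suzuki–Miyaura coupling.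
- Enabling feature: chain C9 and C10 are unbranched primary carbons, C10 being eleven methylenes away from pyrrole C3. The only other functions, N1–H and the C2 methyl ester (together a vinylogous carbamate), should be inert to 9-BBN and to hydrated phosphate.
- Stereochemistry: the target has no stereocentre and no stereogenic double bond; the racemic carbinol carbon of the Henry adduct becomes sp2 pyrrole C3.

Key step: step 6

Remark: 9-BBN is drawn as its monomer, and the racemic centres of 7 and 8 are drawn without configuration.

**Step 1**
Reactants: 1 11-bromoundec-1-ene; 2 ethylene oxide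
Product: 4 tridec-12-en-1-ol, via undec-10-en-1-ylmagnesium bromide 3 (not isolated)
Conditions: Mg, I2 (cat.), THF, reflux; then CuI (10 mol %), 2 (THF solution, 1.5 equiv), −30 → 0 °C; 1 M HCl
Reagents that add atoms: none
Why: The primary Grignard reagent 3 should open ethylene oxide by Cu(I)-assisted SN2 attack at carbon (Grignard epoxide opening), a two-carbon homologation to the primary alcohol that leaves the remote terminal alkene untouched.

**Step 2**
Reactants: 4 tridec-12-en-1-ol
Product: 5 tridec-12-enal
Conditions: PhI(OAc)2 (1.1 equiv), TEMPO (10 mol %), CH2Cl2, rt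
Reagents that add atoms: none
Why: The oxoammonium-mediated TEMPO/PhI(OAc)2 oxidation of a primary alcohol should stop at the aldehyde and does not touch the terminal alkene.

**Step 3**
Reactants: 5 tridec-12-enal; 6 nitromethane
Product: 7 (±)-1-nitrotetradec-13-en-2-ol
Conditions: 6 (10 equiv), KOtBu (5 mol %), THF/t-BuOH, 0 °C → rt
Reagents that add atoms: none
Why: Henry (nitroaldol) addition of the nitromethane nitronate to the unhindered aldehyde; the new carbinol centre forms as a racemate, which is immaterial because this carbon becomes pyrrole C3 in step 5.

**Step 4**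
Reactants: 7 (±)-1-nitrotetradec-13-en-2-ol
Product: 8 (±)-1-nitrotetradec-13-en-2-yl acetate
Conditions: Ac2O (1.3 equiv), conc. H2SO4 (cat.), neat, 0 °C → rt
Reagents that add atoms: acetic anhydride, CC(=O)OC(C)=O
Why: Acid-catalysed O-acetylation turns the hydroxyl into a leaving group for the later E1cB elimination, and the absence of base should prevent premature release of the polymerisable nitroalkene.

**Step 5**
Reactants: 8 (±)-1-nitrotetradec-13-en-2-yl acetate; 9 methyl isocyanoacetate
Product: 11 methyl 3-(dodec-11-en-1-yl)-1H-pyrrole-2-carboxylate, via (E)-1-nitrotetradeca-1,13-diene 10 (not isolated)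
Conditions: 9 (1.1 equiv), DBU (2.2 equiv), THF, 0 °C → rt
Reagents that add atoms: none
Why: Barton–Zard pyrrole synthesis: DBU eliminates acetic acid from 8 to give nitroalkene 10, the isocyanoacetate carbanion adds in Michael fashion to its alkyl-bearing carbon (pyrrole C2–C3 bond), the nitronate closes 5-endo-dig onto the isocyanide carbon (C4–C5 bond), and loss of nitrite plus a 1,5-H shift aromatise, so the chain sits at C3 next to the ester and C4 stays unsubstituted.

**Step 6**
Reactants: 11 methyl 3-(dodec-11-en-1-yl)-1H-pyrrole-2-carboxylate; 12 1-bromononane
Product: 14 methyl 3-henicosyl-1H-pyrrole-2-carboxylate (CNP0394803.0), via B-alkyl-9-BBN adduct 13 (not isolated)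
Conditions: 9-BBN (1.1 equiv), THF, 0 °C → rt; then 12 (1.3 equiv), Pd(OAc)2 (4 mol %), PCy3 (8 mol %), K3PO4·H2O (1.3 equiv), THF, rt
Reagents that add atoms: none
Why: 9-BBN should add anti-Markovnikov to the terminal alkene of 11 and place boron on the terminal carbon (13); Pd(0)/PCy3 then undergoes SN2-type oxidative addition to 1-bromononane, the phosphate/water-activated borate of 13 transfers its primary alkyl group, and reductive elimination forms the C9–C10 sp3–sp3 bond. The closest known reaction type is the B-alkyl Suzuki–Miyaura alkyl–alkyl coupling of primary alkyl bromides bearing β-hydrogens with alkyl-9-BBN reagents under Pd/trialkylphosphine catalysis at room temperature. No ring is closed and no stereocentre is created. The step needs regioselective hydroboration (secured by the steric demand of 9-BBN at a monosubstituted alkene), chemoselectivity for the alkene over the C2 ester and N1–H (secured because the ester is a deactivated vinylogous carbamate and the pyrrole nitrogen is non-basic), and reductive elimination ahead of β-hydride elimination (secured by the bulky, electron-rich PCy3). Coupling at carbon ahead of N-alkylation rests on the weak, heterogeneous hydrated phosphate base in THF at room temperature.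

**Compound list**

1 | 11-bromoundec-1-ene | C=CCCCCCCCCCBr | starting material
2 | ethylene oxide (oxirane) | C1CO1 | starting material
3 | undec-10-en-1-ylmagnesium bromide (formed in situ) | C=CCCCCCCCCC[Mg]Br | intermediate
4 | tridec-12-en-1-ol | C=CCCCCCCCCCCCO | intermediate
5 | tridec-12-enal | C=CCCCCCCCCCCC=O | intermediate
6 | nitromethane | C[N+](=O)[O-] | starting material
7 | (±)-1-nitrotetradec-13-en-2-ol | C=CCCCCCCCCCCC(O)C[N+](=O)[O-] | intermediate
8 | (±)-1-nitrotetradec-13-en-2-yl acetate | C=CCCCCCCCCCCC(OC(C)=O)C[N+](=O)[O-] | intermediate
9 | methyl isocyanoacetate | [C-]#[N+]CC(=O)OC | starting material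
10 | (E)-1-nitrotetradeca-1,13-diene (formed in situ) | C=CCCCCCCCCCC/C=C/[N+](=O)[O-] | intermediate
11 | methyl 3-(dodec-11-en-1-yl)-1H-pyrrole-2-carboxylate | C=CCCCCCCCCCCc1cc[nH]c1C(=O)OC | intermediate
12 | 1-bromononane | CCCCCCCCCBr | starting material
13 | methyl 3-[12-(9-borabicyclo[3.3.1]nonan-9-yl)dodecyl]-1H-pyrrole-2-carboxylate (formed in situ) | COC(=O)c1[nH]ccc1CCCCCCCCCCCCB1C2CCCC1CCC2 | intermediate
14 | methyl 3-henicosyl-1H-pyrrole-2-carboxylate (CNP0394803.0) | CCCCCCCCCCCCCCCCCCCCCc1cc[nH]c1C(=O)OC | target

**Step count**

Total step count: 6. Longest linear sequence: 6 steps (1 → 4 → 5 → 7 → 8 → 11 → 14).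

**Steps most likely to fail**

1. Step 6. Protodeboronation of the alkylborane or β-hydride elimination of the nonyl–palladium species may outrun transmetalation, and the pyrrole nitrogen may be alkylated by 1-bromononane under the phosphate base. The fallback sets out from 11 and comes back to the route at 14; it forms the same bond as a C=C by carbonyl olefination. Hydroboration of 11 with 9-BBN and oxidation with NaBO3·4H2O should give methyl 3-(12-hydroxydodecyl)-1H-pyrrole-2-carboxylate F1. Oxidation with Dess–Martin periodinane (NaHCO3, CH2Cl2) should give methyl 3-(12-oxododecyl)-1H-pyrrole-2-carboxylate F2. Wittig olefination with the ylide from commercial nonyltriphenylphosphonium bromide and NaHMDS (excess, the first equivalent being taken up by N–H; THF, −78 °C → rt) should give methyl 3-[(12Z)-henicos-12-en-1-yl]-1H-pyrrole-2-carboxylate F3. Hydrogenation (H2, Pd/C, EtOAc, rt) should then saturate the chain to 14 without touching the electron-poor pyrrole.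

2. Step 5. Anionic oligomerisation of the 2-unsubstituted nitroalkene, or a second Michael addition of the first adduct to another nitroalkene molecule, may compete with ring closure. The fallback sets out from 5 and comes back at 11; it replaces the nitro group by a sulfone as activating and leaving group and bypasses steps 3 and 4. Horner–Wadsworth–Emmons olefination of 5 with commercial diethyl [(phenylsulfonyl)methyl]phosphonate (NaH, THF, 0 °C → rt) should give [(1E)-tetradeca-1,13-dien-1-ylsulfonyl]benzene F4. Treatment of F4 with methyl isocyanoacetate 9 and KOtBu in THF should give 11 by Michael addition, 5-endo-dig closure and loss of benzenesulfinate, with the same regiochemistry as the nitro route.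

3. Step 1. Halide-mediated opening of ethylene oxide to the halohydrin and Wurtz homocoupling during Grignard formation may erode the homologation. The fallback sets out from 1 and comes back at 4; it uses a malonate as the two-carbon unit. Alkylation of dimethyl malonate with 1 (NaH, THF/DMF, 60 °C) should give dimethyl 2-(undec-10-en-1-yl)propanedioate F5. Krapcho demethoxycarbonylation (LiCl, H2O, DMSO, 150 °C) should give methyl tridec-12-enoate F6. Reduction with LiAlH4 (THF, 0 °C) should give alcohol 4.

**Further compounds**

F1 | step 6 | methyl 3-(12-hydroxydodecyl)-1H-pyrrole-2-carboxylate | COC(=O)c1[nH]ccc1CCCCCCCCCCCCO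
F2 | step 6 | methyl 3-(12-oxododecyl)-1H-pyrrole-2-carboxylate | COC(=O)c1[nH]ccc1CCCCCCCCCCCC=O
F3 | step 6 | methyl 3-[(12Z)-henicos-12-en-1-yl]-1H-pyrrole-2-carboxylate | CCCCCCCC/C=C\CCCCCCCCCCCc1cc[nH]c1C(=O)OC
F4 | step 5 | [(1E)-tetradeca-1,13-dien-1-ylsulfonyl]benzene | C=CCCCCCCCCCC/C=C/S(=O)(=O)c1ccccc1
F5 | step 1 | dimethyl 2-(undec-10-en-1-yl)propanedioate | C=CCCCCCCCCCC(C(=O)OC)C(=O)OC
F6 | step 1 | methyl tridec-12-enoate | C=CCCCCCCCCCCC(=O)OC
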